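## Retrosynthetic overview

1. Target 26 ⇒ ester C–O bond: 6‑hydroxy germacranolide 20 + bis‑TES (R)‑2‑methylglyceric acid 24 (from (R)‑2‑methylserine).
2. 20 ⇒ C6–C7 bond (key step): open‑chain enal / 3‑(bromomethyl)butenolide 18. One intramolecular CrCl2 allylation closes the ten‑membered ring, sets C6 and C7 from C8 and unveils the exo‑methylene lactone.
3. 18 ⇒ butenolide by ring‑closing metathesis of the 2‑(bromomethyl)acrylate of triene diol 12; C8 is the only stereocentre carried in.
4. 12 ⇒ C1–C2 bond: B‑alkyl Suzuki coupling of (E)‑vinyl iodide 6 (Sharpless resolution, Negishi carboalumination) with dienol 10 (anti‑carbomagnesiation fixes the C4=C5 geometry).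
5. Ring order: five‑membered lactone first (step 8), ten‑membered carbocycle second (step 11).

Assumption: 7, 8, 14 and 21 are catalogue compounds; ring atoms are referred to by germacrane numbering (C8 carries the lactone oxygen, C6 the ester, C15 the acetoxymethyl carbon).

## Route

Step 1
Reactants: 1 acrolein; 2 propargyl bromide
Product: 3 rac-hex-1-en-5-yn-3-ol
Conditions: Zn dust, THF/sat. aq. NH4Cl, 0 °C
Reagents that add atoms: none
Why: Zinc‑mediated Barbier propargylation adds 1,2 to the enal with SE2' transposition to give the homopropargylic alcohol; C8 is formed racemic and resolved in step 2.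

Step 2
Reactants: 3 rac-hex-1-en-5-yn-3-ol
Product: 4 (3S)-hex-1-en-5-yn-3-ol
Conditions: Ti(OiPr)4 (10 mol%), D‑(−)‑DIPT (15 mol%), t‑BuOOH (0.6 equiv), 4 Å MS, CH2Cl2, −20 °C, to about 55% conversion
Reagents that add atoms: none
Why: Sharpless kinetic resolution; with D‑(−)‑tartrate the (R)‑alcohol is epoxidised much faster, so the unreacted (S)‑alcohol (C8) is recovered in high ee.

Step 3
Reactants: 4 (3S)-hex-1-en-5-yn-3-ol
Product: 6 (3S,5E)-6-iodo-5-methylhexa-1,5-dien-3-ol, via alkenylalane 5 (not isolated)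
Conditions: Me3Al (3 equiv), Cp2ZrCl2 (0.25 equiv), CH2Cl2, 0 °C→rt; then I2, THF, −30→0 °C; aq. KNaC4H4O6 work‑up
Reagents that add atoms: trimethylaluminium, C[Al](C)C (methyl C14; the AlMe2 groups stay only in 5); iodine, II
Why: Negishi zirconium‑catalysed carboalumination adds Me and Al syn across the terminal alkyne with Me on the internal carbon, and iodinolysis with retention gives the (E)‑iodide (C1=C10 geometry); the hydroxyl is only converted to its aluminium alkoxide.

Step 4
Reactants: 7 4-[(tert-butyldimethylsilyl)oxy]but-2-yn-1-ol; 8 vinylmagnesium chloride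
Product: 10 (2E)-4-[(tert-butyldimethylsilyl)oxy]-2-ethenylbut-2-en-1-ol, via magnesium chelate 9 (not isolated)
Conditions: 8 (4 equiv), THF/cyclohexane, reflux, 12 h; then sat. aq. NH4Cl, 0 °C
Reagents that add atoms: none
Why: Alkoxide‑directed anti‑carbomagnesiation of a propargylic alcohol puts vinyl on the proximal alkyne carbon and magnesium on the distal one in a five‑membered chelate, so protonation leaves vinyl cis to CH2OTBS, which is the cis C3/C6 relationship across C4=C5.

Step 5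
Reactants: 10 (2E)-4-[(tert-butyldimethylsilyl)oxy]-2-ethenylbut-2-en-1-ol; 6 (3S,5E)-6-iodo-5-methylhexa-1,5-dien-3-ol
Product: 12 (3S,5E,9E)-11-[(tert-butyldimethylsilyl)oxy]-9-(hydroxymethyl)-5-methylundeca-1,5,9-trien-3-ol, via bis(9-BBN) adduct 11 (not isolated)
Conditions: 9‑BBN (2.2 equiv), THF, 0 °C→rt; then aq. Cs2CO3 (3 equiv, also destroys excess borane), 6, PdCl2(dppf) (5 mol%), AsPh3 (5 mol%), DMF, rt
Reagents that add atoms: 9‑BBN, [H]B1C2CCCC1CCC2 (its boron and carbons stay only in 11; 12 keeps only a hydrogen from it)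
Why: 9‑BBN hydroborates only the monosubstituted diene terminus (the OH is tied up as a borinate), and B‑alkyl Suzuki–Miyaura coupling joins C2 to C1 of the vinyl iodide with retention of the (E) geometry; no stereocentre is formed.

Step 6
Reactants: 12 (3S,5E,9E)-11-[(tert-butyldimethylsilyl)oxy]-9-(hydroxymethyl)-5-methylundeca-1,5,9-trien-3-ol
Product: 13 (3S,5E,9E)-9-(acetoxymethyl)-11-[(tert-butyldimethylsilyl)oxy]-5-methylundeca-1,5,9-trien-3-ol
Conditions: AcCl (1.05 equiv), 2,4,6‑collidine, CH2Cl2, −78 °C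
Reagents that add atoms: acetyl chloride, CC(=O)Cl
Why: Kinetically selective acylation of the primary allylic alcohol over the secondary one at low temperature.

Step 7
Reactants: 13 (3S,5E,9E)-9-(acetoxymethyl)-11-[(tert-butyldimethylsilyl)oxy]-5-methylundeca-1,5,9-trien-3-ol; 14 2-(bromomethyl)prop-2-enoic acid
Product: 15 (3S,5E,9E)-9-(acetoxymethyl)-11-[(tert-butyldimethylsilyl)oxy]-5-methylundeca-1,5,9-trien-3-yl 2-(bromomethyl)prop-2-enoate
Conditions: DCC, DMAP (5 mol%), CH2Cl2, 0 °C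
Reagents that add atoms: none
Why: Steglich esterification of the C8 alcohol with retention (its C–O bond is not broken); low temperature and only catalytic DMAP spare the allylic bromide.

Step 8
Reactants: 15 (3S,5E,9E)-9-(acetoxymethyl)-11-[(tert-butyldimethylsilyl)oxy]-5-methylundeca-1,5,9-trien-3-yl 2-(bromomethyl)prop-2-enoate
Product: 16 (5S)-5-[(2E,6E)-6-(acetoxymethyl)-8-[(tert-butyldimethylsilyl)oxy]-2-methylocta-2,6-dien-1-yl]-3-(bromomethyl)furan-2(5H)-one
Conditions: second‑generation Grubbs catalyst (H2IMes)(PCy3)Cl2Ru=CHPh (5 mol%), CH2Cl2 (5 mM), 40 °C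
Reagents that add atoms: none
Why: Ring‑closing metathesis between the terminal vinyl group and the 1,1‑disubstituted acrylate forms the butenolide and expels ethene; the trisubstituted alkenes are inert and C8 is untouched.

Step 9
Reactants: 16 (5S)-5-[(2E,6E)-6-(acetoxymethyl)-8-[(tert-butyldimethylsilyl)oxy]-2-methylocta-2,6-dien-1-yl]-3-(bromomethyl)furan-2(5H)-one
Product: 17 (5S)-5-[(2E,6E)-6-(acetoxymethyl)-8-hydroxy-2-methylocta-2,6-dien-1-yl]-3-(bromomethyl)furan-2(5H)-one
Conditions: 48% aq. HF, MeCN, 0 °C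
Reagents that add atoms: none
Why: Acidic fluoride cleavage of the primary allylic TBS ether; acetate, butenolide and allylic bromide are stable to these conditions.

Step 10
Reactants: 17 (5S)-5-[(2E,6E)-6-(acetoxymethyl)-8-hydroxy-2-methylocta-2,6-dien-1-yl]-3-(bromomethyl)furan-2(5H)-one
Product: 18 (5S)-5-[(2E,6E)-6-(acetoxymethyl)-2-methyl-8-oxoocta-2,6-dien-1-yl]-3-(bromomethyl)furan-2(5H)-one
Conditions: Dess–Martin periodinane, CH2Cl2, 0 °C→rt; used at once
Reagents that add atoms: none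
Why: Dess–Martin oxidation of the primary allylic alcohol to the enal is fast and mild enough to avoid E/Z isomerisation of the β,β‑disubstituted enal.

Step 11
Reactants: 18 (5S)-5-[(2E,6E)-6-(acetoxymethyl)-2-methyl-8-oxoocta-2,6-dien-1-yl]-3-(bromomethyl)furan-2(5H)-one
Product: 20 (6R,7S,8S)-15-acetoxy-6-hydroxygermacra-1(10),4,11(13)-trien-12,8-olide, via allylchromium dichloride 19 (not isolated)
Conditions: CrCl2 (8 equiv), THF/DMF 9:1, rt, syringe‑pump addition of 18 over 12 h to 2 mM; then aq. NH4Cl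
Reagents that add atoms: chromium dichloride, Cl[Cr]Cl (chromium and chlorine stay only in 19)
Why: Proposed new method: two equivalents of divalent chromium reduce the allylic bromide to allylchromium 19, which adds 1,2 to the tethered enal through its γ‑carbon C7 in a chair‑like six‑membered transition state; the ring‑fixed (E)‑type allyl geometry with the enal substituent equatorial gives the anti C6/C7 relationship, bond formation on the butenolide face opposite the C9 tether gives the trans‑fused lactone, the exo‑methylene appears by allyl transposition, and the cis C4=C5 turn plus high dilution favour ten‑membered closure; the closest known reactions are the intermolecular chromium‑, zinc‑ or indium‑mediated Barbier allylations of aldehydes with 3‑(bromomethyl)butenolides and the Nozaki–Hiyama–Kishi‑type allylative macrocyclisations of 2‑(bromomethyl)acrylates to ten‑membered germacranolide rings.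

Step 12
Reactants: 21 (2R)-2-amino-3-hydroxy-2-methylpropanoic acid
Product: 22 (2R)-2,3-dihydroxy-2-methylpropanoic acid
Conditions: NaNO2, 1 M aq. H2SO4, 0 °C→rt
Reagents that add atoms: water, O
Why: Nitrous acid deamination (diazotisation) goes with overall retention by double inversion through carboxylate participation, as for serine to glyceric acid, so the (R) centre is kept.

Step 13
Reactants: 22 (2R)-2,3-dihydroxy-2-methylpropanoic acid
Product: 24 (2R)-2-methyl-2,3-bis[(triethylsilyl)oxy]propanoic acid, via tris-silylated ester 23 (not isolated)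
Conditions: TESOTf (3.3 equiv), 2,6‑lutidine, CH2Cl2, −78→0 °C; then THF/H2O, rt
Reagents that add atoms: triethylsilyl trifluoromethanesulfonate, CC[Si](CC)(CC)OS(=O)(=O)C(F)(F)F
Why: Exhaustive silylation (TESOTf also silylates the tertiary alcohol) followed by selective hydrolysis of the labile silyl ester; the stereocentre is not touched.

Step 14
Reactants: 20 (6R,7S,8S)-15-acetoxy-6-hydroxygermacra-1(10),4,11(13)-trien-12,8-olide; 24 (2R)-2-methyl-2,3-bis[(triethylsilyl)oxy]propanoic acid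
Product: 25 (6R,7R,8S)-15-acetoxy-6-{[(2R)-2-methyl-2,3-bis(triethylsilyloxy)propanoyl]oxy}germacra-1(10),4,11(13)-trien-12,8-olide
Conditions: MNBA (2‑methyl‑6‑nitrobenzoic anhydride), DMAP, Et3N, toluene, rt→40 °C
Reagents that add atoms: none
Why: Shiina esterification (mixed anhydride, DMAP acyl transfer) acylates the C6 alcohol with retention at C6; the acid α‑carbon is quaternary and cannot epimerise.

Step 15
Reactants: 25 (6R,7R,8S)-15-acetoxy-6-{[(2R)-2-methyl-2,3-bis(triethylsilyloxy)propanoyl]oxy}germacra-1(10),4,11(13)-trien-12,8-olide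
Product: 26 (6R,7R,8S)-15-acetoxy-6-{[(2R)-2,3-dihydroxy-2-methylpropanoyl]oxy}germacra-1(10),4,11(13)-trien-12,8-olide
Conditions: HF·pyridine, pyridine/THF, 0 °C→rt
Reagents that add atoms: none
Why: Buffered fluoride desilylation removes both TES ethers without acid strong enough to trigger transannular cyclisation of the 1,5‑diene; acetate, esters and the α‑methylene lactone are stable and no stereocentre is affected.

## Compound list

1 | acrolein | C=CC=O | starting material
2 | propargyl bromide | C#CCBr | starting material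
3 | rac-hex-1-en-5-yn-3-ol | C=CC(O)CC#C | intermediate
4 | (3S)-hex-1-en-5-yn-3-ol | C=C[C@@H](O)CC#C | intermediate
5 | alkenylalane: dimethylaluminium (3S,5E)-6-(dimethylalumanyl)-5-methylhexa-1,5-dien-3-olate | C=C[C@@H](O[Al](C)C)C/C(C)=C/[Al](C)C | intermediate
6 | (3S,5E)-6-iodo-5-methylhexa-1,5-dien-3-ol | C=C[C@@H](O)C/C(C)=C/I | intermediate
7 | 4-[(tert-butyldimethylsilyl)oxy]but-2-yn-1-ol | OCC#CCO[Si](C)(C)C(C)(C)C | starting material
8 | vinylmagnesium chloride | C=C[Mg]Cl | starting material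
9 | magnesium chelate: 3-{[(tert-butyldimethylsilyl)oxy]methyl}-4-ethenyl-2,5-dihydro-1,2-oxamagnesole | C=CC1=C(CO[Si](C)(C)C(C)(C)C)[Mg]OC1 | intermediate
10 | (2E)-4-[(tert-butyldimethylsilyl)oxy]-2-ethenylbut-2-en-1-ol (vinyl cis to CH2OTBS) | OC/C(C=C)=C/CO[Si](C)(C)C(C)(C)C | intermediate
11 | bis(9-BBN) adduct of 10: O‑borinate at C15 and B‑alkyl borane at C2 | B1(OC/C(CCB2C3CCCC2CCC3)=C/CO[Si](C)(C)C(C)(C)C)C2CCCC1CCC2 | intermediate
12 | (3S,5E,9E)-11-[(tert-butyldimethylsilyl)oxy]-9-(hydroxymethyl)-5-methylundeca-1,5,9-trien-3-ol | C=C[C@@H](O)C/C(C)=C/CC/C(CO)=C\CO[Si](C)(C)C(C)(C)C | intermediate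
13 | (3S,5E,9E)-9-(acetoxymethyl)-11-[(tert-butyldimethylsilyl)oxy]-5-methylundeca-1,5,9-trien-3-ol | C=C[C@@H](O)C/C(C)=C/CC/C(COC(C)=O)=C\CO[Si](C)(C)C(C)(C)C | intermediate
14 | 2-(bromomethyl)prop-2-enoic acid | C=C(CBr)C(=O)O | starting material
15 | (3S,5E,9E)-9-(acetoxymethyl)-11-[(tert-butyldimethylsilyl)oxy]-5-methylundeca-1,5,9-trien-3-yl 2-(bromomethyl)prop-2-enoate | C=C[C@@H](OC(=O)C(=C)CBr)C/C(C)=C/CC/C(COC(C)=O)=C\CO[Si](C)(C)C(C)(C)C | intermediate
16 | (5S)-5-[(2E,6E)-6-(acetoxymethyl)-8-[(tert-butyldimethylsilyl)oxy]-2-methylocta-2,6-dien-1-yl]-3-(bromomethyl)furan-2(5H)-one | BrCC1=C[C@H](C/C(C)=C/CC/C(COC(C)=O)=C\CO[Si](C)(C)C(C)(C)C)OC1=O | intermediate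
17 | (5S)-5-[(2E,6E)-6-(acetoxymethyl)-8-hydroxy-2-methylocta-2,6-dien-1-yl]-3-(bromomethyl)furan-2(5H)-one | BrCC1=C[C@H](C/C(C)=C/CC/C(COC(C)=O)=C\CO)OC1=O | intermediate
18 | (5S)-5-[(2E,6E)-6-(acetoxymethyl)-2-methyl-8-oxoocta-2,6-dien-1-yl]-3-(bromomethyl)furan-2(5H)-one | BrCC1=C[C@H](C/C(C)=C/CC/C(COC(C)=O)=C\C=O)OC1=O | intermediate
19 | allylchromium dichloride derived from 18 (CrCl2 in place of Br) | Cl[Cr](Cl)CC1=C[C@H](C/C(C)=C/CC/C(COC(C)=O)=C\C=O)OC1=O | intermediate
20 | (6R,7S,8S)-15-acetoxy-6-hydroxygermacra-1(10),4,11(13)-trien-12,8-olide (1(10)E; C3 and C6 cis across C4=C5; H6/H7 trans, H7/H8 trans) | C=C1C(=O)O[C@H]2C/C(C)=C/CC/C(COC(C)=O)=C\[C@@H](O)[C@H]12 | intermediate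
21 | (2R)-2-amino-3-hydroxy-2-methylpropanoic acid ((R)-2-methylserine) | C[C@@](N)(CO)C(=O)O | starting material
22 | (2R)-2,3-dihydroxy-2-methylpropanoic acid | C[C@@](O)(CO)C(=O)O | intermediate
23 | triethylsilyl (2R)-2-methyl-2,3-bis[(triethylsilyl)oxy]propanoate | C[C@@](O[Si](CC)(CC)CC)(CO[Si](CC)(CC)CC)C(=O)O[Si](CC)(CC)CC | intermediate
24 | (2R)-2-methyl-2,3-bis[(triethylsilyl)oxy]propanoic acid | C[C@@](O[Si](CC)(CC)CC)(CO[Si](CC)(CC)CC)C(=O)O | intermediate
25 | (6R,7R,8S)-15-acetoxy-6-{[(2R)-2-methyl-2,3-bis(triethylsilyloxy)propanoyl]oxy}germacra-1(10),4,11(13)-trien-12,8-olide | C=C1C(=O)O[C@H]2C/C(C)=C/CC/C(COC(C)=O)=C\[C@@H](OC(=O)[C@](C)(O[Si](CC)(CC)CC)CO[Si](CC)(CC)CC)[C@H]12 | intermediate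
26 | CNP0426025.2: (6R,7R,8S)-15-acetoxy-6-{[(2R)-2,3-dihydroxy-2-methylpropanoyl]oxy}germacra-1(10),4,11(13)-trien-12,8-olide | C=C1C(=O)O[C@H]2C/C(C)=C/CC/C(COC(C)=O)=C\[C@@H](OC(=O)[C@](C)(O)CO)[C@H]12 | target

## Summary

Total step count: 15.
Longest linear sequence: 12 steps (1, 2, 3, 5, 6, 7, 8, 9, 10, 11, 14, 15).

Three steps most likely to fail:

Step 11 (ring closure). It may give oligomers, attack through the CH2 carbon (a twelve‑membered ring), or the wrong C6/C7 or ring‑fusion diastereomer. The fallback sets out from 6 and 10 and comes back at 20; it makes the C6–C7 bond between two molecules and closes the ring at C1–C2 instead.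
- 6 is esterified with 14 (DCC) to (3S,5E)-6-iodo-5-methylhexa-1,5-dien-3-yl 2-(bromomethyl)prop-2-enoate F1, which second‑generation Grubbs catalyst closes to (5S)-3-(bromomethyl)-5-[(2E)-3-iodo-2-methylprop-2-en-1-yl]furan-2(5H)-one F2.
- 10 is acetylated (Ac2O, pyridine) to (2E)-4-[(tert-butyldimethylsilyl)oxy]-2-ethenylbut-2-en-1-yl acetate F3, desilylated (aq. HF) to (2E)-2-ethenyl-4-hydroxybut-2-en-1-yl acetate F4 and oxidised (Dess–Martin periodinane) to (2E)-2-ethenyl-4-oxobut-2-en-1-yl acetate F5.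
- Intermolecular CrCl2‑mediated allylation of F5 by F2, where anti addition trans to the C8 substituent is the normal outcome, gives [(2E,4R)-2-ethenyl-4-hydroxy-4-{(2S,3S)-2-[(2E)-3-iodo-2-methylprop-2-en-1-yl]-4-methylidene-5-oxooxolan-3-yl}but-2-en-1-yl] acetate F6.
- 9‑BBN hydroborates the diene terminus, which reacts far faster than the electron‑poor exo‑methylene, and ties up the hydroxyl, giving the bis(9-BBN) adduct F7. Intramolecular B‑alkyl Suzuki coupling (PdCl2(dppf), AsPh3, Cs2CO3, DMF/H2O, 1 mM) then forms C1–C2 and gives 20.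

Step 14 (acylation of a hindered ring alcohol with a bulky α,α‑disubstituted bis‑silyl acid). It may be slow or deliver the aryl ester instead. The fallback sets out from 22 and 20 and comes back at 26; it changes the protecting group, the acyl donor and the final deprotection.
- 22 is converted with 2,2‑dimethoxypropane/TsOH into (4R)-2,2,4-trimethyl-1,3-dioxolane-4-carboxylic acid F8 and with oxalyl chloride into (4R)-2,2,4-trimethyl-1,3-dioxolane-4-carbonyl chloride F9.
- This small, tied‑back acyl chloride acylates 20 (Et3N, DMAP, CH2Cl2) to (6R,7R,8S)-15-acetoxy-6-{[(4R)-2,2,4-trimethyl-1,3-dioxolane-4-carbonyl]oxy}germacra-1(10),4,11(13)-trien-12,8-olide F10.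
- 80% aq. AcOH at 40 °C hydrolyses the acetal to 26.

Step 4 (carbomagnesiation). At reflux the alkenylmagnesium may lose silyloxide to give a vinylallene, or the addition may stall. The fallback sets out from 7 and comes back at 10.
- Hydroxyl‑directed ruthenium‑catalysed trans‑hydrostannation (Bu3SnH, [Cp*RuCl]4, CH2Cl2) places tin on the alkyne carbon next to the free OH and gives (2Z)-4-[(tert-butyldimethylsilyl)oxy]-2-(tributylstannyl)but-2-en-1-ol F11.
- Stille coupling with vinyl bromide (Pd(PPh3)4, CuI, DMF) replaces tin with retention and gives 10.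

Further compounds

F1 | step 11 | (3S,5E)-6-iodo-5-methylhexa-1,5-dien-3-yl 2-(bromomethyl)prop-2-enoate | C=C[C@@H](OC(=O)C(=C)CBr)C/C(C)=C/I
F2 | step 11 | (5S)-3-(bromomethyl)-5-[(2E)-3-iodo-2-methylprop-2-en-1-yl]furan-2(5H)-one | BrCC1=C[C@H](C/C(C)=C/I)OC1=O
F3 | step 11 | (2E)-4-[(tert-butyldimethylsilyl)oxy]-2-ethenylbut-2-en-1-yl acetate | CC(=O)OC/C(C=C)=C/CO[Si](C)(C)C(C)(C)C
F4 | step 11 | (2E)-2-ethenyl-4-hydroxybut-2-en-1-yl acetate | CC(=O)OC/C(C=C)=C/CO
F5 | step 11 | (2E)-2-ethenyl-4-oxobut-2-en-1-yl acetate | CC(=O)OC/C(C=C)=C/C=O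
F6 | step 11 | [(2E,4R)-2-ethenyl-4-hydroxy-4-{(2S,3S)-2-[(2E)-3-iodo-2-methylprop-2-en-1-yl]-4-methylidene-5-oxooxolan-3-yl}but-2-en-1-yl] acetate | C=C1C(=O)O[C@@H](C/C(C)=C/I)[C@@H]1[C@H](O)/C=C(\C=C)COC(C)=O
F7 | step 11 | bis(9-BBN) adduct of F6 (O‑borinate at C6, B‑alkyl borane at C2) | C=C1C(=O)O[C@@H](C/C(C)=C/I)[C@@H]1[C@H](OB1C2CCCC1CCC2)/C=C(\CCB1C2CCCC1CCC2)COC(C)=O
F8 | step 14 | (4R)-2,2,4-trimethyl-1,3-dioxolane-4-carboxylic acid | C[C@]1(C(=O)O)COC(C)(C)O1
F9 | step 14 | (4R)-2,2,4-trimethyl-1,3-dioxolane-4-carbonyl chloride | C[C@]1(C(=O)Cl)COC(C)(C)O1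
F10 | step 14 | (6R,7R,8S)-15-acetoxy-6-{[(4R)-2,2,4-trimethyl-1,3-dioxolane-4-carbonyl]oxy}germacra-1(10),4,11(13)-trien-12,8-olide | C=C1C(=O)O[C@H]2C/C(C)=C/CC/C(COC(C)=O)=C\[C@@H](OC(=O)[C@@]3(C)COC(C)(C)O3)[C@H]12
F11 | step 4 | (2Z)-4-[(tert-butyldimethylsilyl)oxy]-2-(tributylstannyl)but-2-en-1-ol | OC/C(=C/CO[Si](C)(C)C(C)(C)C)[Sn](CCCC)(CCCC)CCCC
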